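**Plan**
- Cuts: (i) O1–C2 of the flavanone pyranone ring (oxa-Michael), with a temporary CO2tBu on C3; (ii) C2=C3 of the resulting benzylidene β-keto ester (Knoevenagel); (iii) the aryl–O bond of the diaryl ether between flavonol O3'' and the flavanone B ring (SNAr); (iv) C3–CO2tBu (Claisen-type carboxylation).
- Forward: kaempferol (both flavone rings ready-made) is benzylated at O7/O4' and O3-arylated with 4-fluorobenzaldehyde; 2,6-dihydroxy-4-methoxyacetophenone is monobenzylated and C-carboxylated; a Knoevenagel condensation joins the halves; the flavanone heterocycle is closed last, and the helpers (CO2tBu, three benzyl groups) are then removed.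
- Enabling feature: C2 is β to the C4 ketone and bound to O1, so O1–C2 is an oxa-Michael bond. C3 (α to C4) can carry a removable carboxyl. C5 and C8a flank C4a and both carry oxygens that descend from the two equivalent hydroxyls of a 2,6-dihydroxy-4-methoxyphenyl ketone, so the choice of nucleophilic oxygen raises no regiochemical question.
- Stereochemistry: the only stereocentre, C2 (S), is set in the ring closure by a bifunctional cinchona thiourea; the E/Z alkylidenes and both C3 epimers of the cyclised ester converge on one compound after decarboxylation.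

Key step: step 6

Assumption: the route is written for the member of the pseudoenantiomeric cinchona–thiourea pair that gives the (2S) series; the facial sense is checked on a model alkylidene.

**Step 1**
Reactants: 1 kaempferol; 2 benzyl bromide
Product: 3 7,4'-di-O-benzylkaempferol
Conditions: BnBr (2.1 equiv), K2CO3 (2.2 equiv), DMF, 0 °C → rt, Ar
Reagents that add atoms: benzyl bromide (2), BrCc1ccccc1
Why: Williamson O-alkylation under mild carbonate base should follow phenol acidity (7-OH > 4'-OH > 3-OH >> 5-OH, the 3- and 5-hydroxyls being hydrogen-bonded to C4=O), so two equivalents of benzyl bromide should cap O7 and O4' first.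

**Step 2**
Reactants: 3 7,4'-di-O-benzylkaempferol; 4 4-fluorobenzaldehyde
Product: 5 flavonol 3-O-(4-formylphenyl) ether
Conditions: 4 (1.5 equiv), K2CO3 (1.5 equiv), degassed DMSO, 90–100 °C, Ar
Reagents that add atoms: none
Why: Nucleophilic aromatic substitution (addition–elimination) of the 3-oxyanion on the para-formyl-activated aryl fluoride should give the diaryl ether, the 5-OH staying chelated to C4=O and oxygen being excluded because flavonolate anions are oxidised by O2.

**Step 3**
Reactants: 6 1-(2,6-dihydroxy-4-methoxyphenyl)ethanone; 2 benzyl bromide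
Product: 7 1-[2-(benzyloxy)-6-hydroxy-4-methoxyphenyl]ethanone
Conditions: BnBr (1.05 equiv), K2CO3 (1.2 equiv), acetone, reflux
Reagents that add atoms: benzyl bromide (2), BrCc1ccccc1
Why: Williamson etherification should stop after one benzylation because the remaining hydroxyl is locked in a hydrogen bond to the acetyl carbonyl, and the two hydroxyls of 6 are equivalent so only one monoether can form.

**Step 4**
Reactants: 7 1-[2-(benzyloxy)-6-hydroxy-4-methoxyphenyl]ethanone; 8 di-tert-butyl dicarbonate
Product: 9 tert-butyl β-keto ester of the A ring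
Conditions: LiHMDS (3.3 equiv), THF, −78 °C; Boc2O (1.1 equiv), −78 → 0 °C; aq. NH4Cl
Reagents that add atoms: di-tert-butyl dicarbonate (8), CC(C)(C)OC(=O)OC(=O)OC(C)(C)C
Why: Claisen-type C-acylation of the lithium dianion (phenoxide plus methyl-ketone enolate, as in acylations of polylithiated o-hydroxyacetophenones) should occur at the more nucleophilic enolate carbon, the third equivalent of base holding the product as its enolate and the poor tert-butoxide leaving group suppressing lactonisation to a 4-hydroxycoumarin.

**Step 5**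
Reactants: 5 flavonol 3-O-(4-formylphenyl) ether; 9 tert-butyl β-keto ester of the A ring
Product: 10 benzylidene β-keto ester (E/Z mixture)
Conditions: piperidine (10 mol %), AcOH (10 mol %), 4 Å MS, toluene, rt
Reagents that add atoms: none
Why: Knoevenagel condensation of the β-keto ester with the aromatic aldehyde under buffered piperidinium acetate with removal of water should give the alkylidene, the buffered medium and the chelated phenol holding back premature racemic ring closure.

**Step 6**
Reactants: 10 benzylidene β-keto ester (E/Z mixture)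
Product: 12 (2S)-tri-O-benzyl flavanone–flavone ether, via tert-butyl (2S)-flavanone-3-carboxylate 11 (not isolated)
Conditions: N-[3,5-bis(trifluoromethyl)phenyl]thiourea of 9-amino-9-deoxy-epi-quinine or 9-amino-9-deoxy-epi-quinidine (10 mol %, whichever pseudoenantiomer leads to (2S)-11), toluene, −25 °C; then TsOH·H2O (1 equiv), 80 °C, same pot
Reagents that add atoms: none
Why: The thiourea N–H pair should hydrogen-bond the 1,3-dicarbonyl of the alkylidene while the quinuclidine nitrogen acts as general base on the chelated phenol, whose oxygen adds to the benzylidene carbon (future C2); enolate protonation gives 11, and TsOH then cleaves the tert-butyl ester (isobutene) and decarboxylates C3. The closest known reaction type is the cinchona-thiourea-catalysed enantioselective intramolecular oxa-Michael addition of 2-hydroxyaryl alkylidene β-keto esters to flavanone-3-carboxylates with one-pot acid decarboxylation. The pyranone ring closes by a 6-endo-trig oxa-Michael addition that forms O1–C2. C2 is set under catalyst control, the chiral pocket fixing which face of the bound alkylidene the phenol reaches; C3 of 11 is an epimerisable β-keto ester centre erased on decarboxylation, and the E and Z alkylidenes, which can interconvert by reversible conjugate addition under the amine catalyst, are expected to funnel into the same (2S) product. The step needs enantioselectivity over the uncatalysed closure and no later loss of configuration: the single free phenol (the other ortho oxygen is benzylated and the flavone 5''-OH is locked in its hydrogen bond to C4''=O), the unpolar solvent and −25 °C should hold back the background reaction, and the acidic decarboxylation avoids the base-mediated retro-oxa-Michael opening that racemises flavanones.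

**Step 7**
Reactants: 12 (2S)-tri-O-benzyl flavanone–flavone ether
Product: 13 target compound
Conditions: H2 (1 atm), 10% Pd/C, THF/MeOH, rt
Reagents that add atoms: none
Why: Hydrogenolysis of the three aryl benzyl ethers over Pd/C under neutral conditions should leave the flavone enol-ether double bond, both ketones, the diaryl ether and the base-labile C2 stereocentre untouched, the run being stopped once the last monobenzyl ether is consumed to avoid reductive opening of the benzylic C2–O1 bond.

**Compound list**
1 | kaempferol, 3,5,7-trihydroxy-2-(4-hydroxyphenyl)-4H-chromen-4-one | O=c1c(O)c(-c2ccc(O)cc2)oc2cc(O)cc(O)c12 | starting material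
2 | benzyl bromide | BrCc1ccccc1 | starting material
3 | 7-(benzyloxy)-2-[4-(benzyloxy)phenyl]-3,5-dihydroxy-4H-chromen-4-one | O=c1c(O)c(-c2ccc(OCc3ccccc3)cc2)oc2cc(OCc3ccccc3)cc(O)c12 | intermediate
4 | 4-fluorobenzaldehyde | O=Cc1ccc(F)cc1 | starting material
5 | 4-({7-(benzyloxy)-2-[4-(benzyloxy)phenyl]-5-hydroxy-4-oxo-4H-chromen-3-yl}oxy)benzaldehyde | O=Cc1ccc(Oc2c(-c3ccc(OCc4ccccc4)cc3)oc3cc(OCc4ccccc4)cc(O)c3c2=O)cc1 | intermediate
6 | 1-(2,6-dihydroxy-4-methoxyphenyl)ethan-1-one | COc1cc(O)c(C(C)=O)c(O)c1 | starting material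
7 | 1-[2-(benzyloxy)-6-hydroxy-4-methoxyphenyl]ethan-1-one | COc1cc(O)c(C(C)=O)c(OCc2ccccc2)c1 | intermediate
8 | di-tert-butyl dicarbonate | CC(C)(C)OC(=O)OC(=O)OC(C)(C)C | starting material
9 | tert-butyl 3-[2-(benzyloxy)-6-hydroxy-4-methoxyphenyl]-3-oxopropanoate | COc1cc(O)c(C(=O)CC(=O)OC(C)(C)C)c(OCc2ccccc2)c1 | intermediate
10 | tert-butyl 2-[2-(benzyloxy)-6-hydroxy-4-methoxybenzoyl]-3-[4-({7-(benzyloxy)-2-[4-(benzyloxy)phenyl]-5-hydroxy-4-oxo-4H-chromen-3-yl}oxy)phenyl]prop-2-enoate (E/Z mixture) | COc1cc(O)c(C(=O)C(=Cc2ccc(Oc3c(-c4ccc(OCc5ccccc5)cc4)oc4cc(OCc5ccccc5)cc(O)c4c3=O)cc2)C(=O)OC(C)(C)C)c(OCc2ccccc2)c1 | intermediate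
11 | tert-butyl (2S)-5-(benzyloxy)-2-[4-({7-(benzyloxy)-2-[4-(benzyloxy)phenyl]-5-hydroxy-4-oxo-4H-chromen-3-yl}oxy)phenyl]-7-methoxy-4-oxo-3,4-dihydro-2H-chromene-3-carboxylate (C3 epimers, not isolated) | COc1cc(OCc2ccccc2)c2c(c1)O[C@H](c1ccc(Oc3c(-c4ccc(OCc5ccccc5)cc4)oc4cc(OCc5ccccc5)cc(O)c4c3=O)cc1)C(C(=O)OC(C)(C)C)C2=O | intermediate
12 | (2S)-5-(benzyloxy)-2-[4-({7-(benzyloxy)-2-[4-(benzyloxy)phenyl]-5-hydroxy-4-oxo-4H-chromen-3-yl}oxy)phenyl]-7-methoxy-2,3-dihydro-4H-chromen-4-one | COc1cc(OCc2ccccc2)c2c(c1)O[C@H](c1ccc(Oc3c(-c4ccc(OCc5ccccc5)cc4)oc4cc(OCc5ccccc5)cc(O)c4c3=O)cc1)CC2=O | intermediate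
13 | (2S)-2-(4-{[5,7-dihydroxy-2-(4-hydroxyphenyl)-4-oxo-4H-chromen-3-yl]oxy}phenyl)-5-hydroxy-7-methoxy-2,3-dihydro-4H-chromen-4-one | COc1cc(O)c2c(c1)O[C@H](c1ccc(Oc3c(-c4ccc(O)cc4)oc4cc(O)cc(O)c4c3=O)cc1)CC2=O | target

**Step count and risks**
Total steps: 7. Longest linear sequence: 5 steps (steps 1, 2, 5, 6, 7 from kaempferol; the A-ring branch, steps 3, 4, 5, 6, 7, is equally long).

Steps most likely to fail:

1. Step 6. The doubly ortho-oxygenated aryl ketone is twisted out of conjugation, so the catalysed closure may be slow; the uncatalysed racemic closure or a reversible retro-oxa-Michael opening may then compete and give insufficient enantiofacial discrimination. Fallback (sets out from 10, comes back at 12): 10 is closed with an achiral amine (Et3N, toluene, rt) to the racemic tert-butyl flavanone-3-carboxylate F1 (not isolated) and decarboxylated in the same pot (TsOH·H2O, 80 °C) to the racemic tri-O-benzyl flavanone–flavone ether F2. Preparative chromatography on a chiral stationary phase then separates 12 from its (2R)-enantiomer F3, which is re-racemised with DBU in THF/MeOH through the ring-opened chalcone back to F2 and recycled.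

2. Step 2. The 3-oxyanion is hindered and weakly nucleophilic (flanked by C4=O and the C2 aryl group), so substitution may be sluggish at temperatures where the flavonolate degrades oxidatively or O5 begins to react. Fallback (sets out from 3, comes back at 5): 3 is O-arylated without metal at room temperature with commercial bis(4-bromophenyl)iodonium triflate (t-BuOK, THF, 0 °C → rt; ligand coupling at iodine(III)) to 7-(benzyloxy)-2-[4-(benzyloxy)phenyl]-3-(4-bromophenoxy)-5-hydroxy-4H-chromen-4-one F4. The aryl bromide is then formylated by palladium-catalysed reductive carbonylation (Pd(OAc)2, di(1-adamantyl)-n-butylphosphine, CO/H2, TMEDA, toluene, 100 °C) to give 5.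

3. Step 4. Boc2O may acylate the phenoxide oxygen instead of the enolate carbon, or the product dianion may lactonise. Fallback (sets out from 7, comes back at 9): the phenol is first silylated (TBSCl, imidazole, DMF) to 1-[2-(benzyloxy)-6-(tert-butyldimethylsilyloxy)-4-methoxyphenyl]ethanone F5. Its simple mono-enolate is carboxylated (LiHMDS 2.2 equiv, THF, −78 °C; Boc2O) to tert-butyl 3-[2-(benzyloxy)-6-(tert-butyldimethylsilyloxy)-4-methoxyphenyl]-3-oxopropanoate F6. Buffered desilylation (TBAF, AcOH, THF, 0 °C) then gives 9.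

**Further compounds**
F1 | step 6 | racemic tert-butyl 5-(benzyloxy)-2-[4-({7-(benzyloxy)-2-[4-(benzyloxy)phenyl]-5-hydroxy-4-oxo-4H-chromen-3-yl}oxy)phenyl]-7-methoxy-4-oxo-3,4-dihydro-2H-chromene-3-carboxylate | COc1cc(OCc2ccccc2)c2c(c1)OC(c1ccc(Oc3c(-c4ccc(OCc5ccccc5)cc4)oc4cc(OCc5ccccc5)cc(O)c4c3=O)cc1)C(C(=O)OC(C)(C)C)C2=O
F2 | step 6 | racemic 5-(benzyloxy)-2-[4-({7-(benzyloxy)-2-[4-(benzyloxy)phenyl]-5-hydroxy-4-oxo-4H-chromen-3-yl}oxy)phenyl]-7-methoxy-2,3-dihydro-4H-chromen-4-one | COc1cc(OCc2ccccc2)c2c(c1)OC(c1ccc(Oc3c(-c4ccc(OCc5ccccc5)cc4)oc4cc(OCc5ccccc5)cc(O)c4c3=O)cc1)CC2=O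
F3 | step 6 | (2R)-5-(benzyloxy)-2-[4-({7-(benzyloxy)-2-[4-(benzyloxy)phenyl]-5-hydroxy-4-oxo-4H-chromen-3-yl}oxy)phenyl]-7-methoxy-2,3-dihydro-4H-chromen-4-one | COc1cc(OCc2ccccc2)c2c(c1)O[C@@H](c1ccc(Oc3c(-c4ccc(OCc5ccccc5)cc4)oc4cc(OCc5ccccc5)cc(O)c4c3=O)cc1)CC2=O
F4 | step 2 | 7-(benzyloxy)-2-[4-(benzyloxy)phenyl]-3-(4-bromophenoxy)-5-hydroxy-4H-chromen-4-one | O=c1c(Oc2ccc(Br)cc2)c(-c2ccc(OCc3ccccc3)cc2)oc2cc(OCc3ccccc3)cc(O)c12
F5 | step 4 | 1-[2-(benzyloxy)-6-(tert-butyldimethylsilyloxy)-4-methoxyphenyl]ethan-1-one | COc1cc(O[Si](C)(C)C(C)(C)C)c(C(C)=O)c(OCc2ccccc2)c1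
F6 | step 4 | tert-butyl 3-[2-(benzyloxy)-6-(tert-butyldimethylsilyloxy)-4-methoxyphenyl]-3-oxopropanoate | COc1cc(O[Si](C)(C)C(C)(C)C)c(C(=O)CC(=O)OC(C)(C)C)c(OCc2ccccc2)c1
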